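**Retrosynthetic overview**
1. Target 38 ⇐ oxidation, desilylation and removal of the linking-carbon oxygen from carbinol 34, which comes from vinyllithium 33 (from vinyl bromide 19) adding to (S)-chroman-2-carbaldehyde 32 (disconnection at ring C6–CH2).
2. Aldehyde 32 ⇐ prochiral chroman-2,2-dimethanol 25 by lipase desymmetrisation (sets chroman C2); one arm becomes CH3, the other CHO.
3. Diol 25 ⇐ Kabbe chromanone annulation of a 2-hydroxyacetophenone with a symmetric ketone (pyran ring built on the purchased arene).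
4. Bromide 19 ⇐ cis-hydrindane-4,6-dione 13 (C-methallylation, regioselective β-bromination, reduction, hydration) ⇐ cis-hydrindanone 9.
5. Ketone 9 ⇐ purchased cyclohexenone ring: Cu-catalysed asymmetric conjugate methylation sets the first quaternary centre, then enolate methylation and 5-exo enolate alkylation close the cyclopentane cis; the two bicycles are joined last.

Assumption: the lipase is taken to acylate the pro-S hydroxymethyl arm of diol 25, as with closely related chroman-2,2-dimethanols, and the ligand antipode in step 2 is the one that gives the (R)-adduct.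

**Route**

Step 1
Reactants: 1 3-chlorocyclohex-2-en-1-one; 2 1-bromo-3-chloropropane
Product: 4 3-(3-chloropropyl)cyclohex-2-en-1-one, via Grignard reagent 3 (not isolated)
Conditions: Mg, THF, 0–15 °C; then 1, CuBr·SMe2 (5 mol %), THF, −40 → 0 °C
Reagents that add atoms: none
Why: Mg inserts only into the C–Br bond, and copper-catalysed conjugate addition–elimination on the β-chloro enone replaces Cl by the chloropropyl chain without forming a stereocentre.

Step 2
Reactants: 4 3-(3-chloropropyl)cyclohex-2-en-1-one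
Product: 6 (R)-3-(3-chloropropyl)-3-methylcyclohex-1-en-1-yl acetate, via aluminium enolate 5 (not isolated)
Conditions: AlMe3 (1.5 equiv), copper thiophene-2-carboxylate Cu(O2CC4H3S) (5 mol %), chiral biphenol phosphoramidite of bis[1-(2-naphthyl)ethyl]amine (10 mol %), Et2O, −30 °C; then Ac2O, −30 → 20 °C
Reagents that add atoms: trimethylaluminium C[Al](C)C; acetic anhydride CC(=O)OC(C)=O
Why: Copper-catalysed asymmetric conjugate addition of AlMe3 to the β,β-disubstituted enone sets the quaternary stereocentre (first stereocentre of the route) under ligand control, and O-acetylation traps the regiodefined enolate.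

Step 3
Reactants: 6 (R)-3-(3-chloropropyl)-3-methylcyclohex-1-en-1-yl acetate
Product: 8 (3R)-3-(3-chloropropyl)-2,3-dimethylcyclohexan-1-one (C2 epimers), via lithium enolate 7 (not isolated)
Conditions: MeLi (2.1 equiv), THF, −20 °C; MeI (5 equiv), −78 → 0 °C; H2O quench
Reagents that add atoms: iodomethane CI
Why: MeLi cleavage of the enol acetate gives the regiodefined lithium enolate, which is C-methylated only at the hindered α-carbon (enolate alkylation); the new CH(CH3) centre forms as a mixture and becomes quaternary in step 4.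

Step 4
Reactants: 8 (3R)-3-(3-chloropropyl)-2,3-dimethylcyclohexan-1-one
Product: 9 (3aS,7aS)-3a,7a-dimethyloctahydro-4H-inden-4-one
Conditions: KOt-Bu (1.5 equiv), NaI (10 mol %), t-BuOH/THF, 25 → 60 °C
Reagents that add atoms: none
Why: Under equilibrating conditions only the more substituted enolate can undergo 5-exo-tet intramolecular alkylation, and the new five-membered ring can only be cis-fused, so the second quaternary methyl is set cis to the first.

Step 5
Reactants: 9 (3aS,7aS)-3a,7a-dimethyloctahydro-4H-inden-4-one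
Product: 10 (3aS,7aS)-3a,7a-dimethyl-1,2,3,3a,7,7a-hexahydro-4H-inden-4-one
Conditions: IBX (2 equiv), DMSO/toluene, 75 °C
Reagents that add atoms: none
Why: IBX dehydrogenation of a ketone with a single enolisable α-CH2 gives one enone, and the quaternary carbons exclude over-oxidation.

Step 6
Reactants: 10 (3aS,7aS)-3a,7a-dimethyl-1,2,3,3a,7,7a-hexahydro-4H-inden-4-one
Product: 12 (3aS,7aS)-6-hydroxy-3a,7a-dimethyloctahydro-4H-inden-4-one (C6 epimers), via boryl ketone 11 (not isolated)
Conditions: B2pin2 (1.1 equiv), CuCl (5 mol %), NaOt-Bu (10 mol %), bis[2-(diphenylphosphino)phenyl] ether (5 mol %), MeOH (2 equiv), THF, 23 °C; then NaBO3·4H2O, THF/H2O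
Reagents that add atoms: sodium perborate [Na+].[Na+].O[B-]1(O)OO[B-](O)(O)OO1
Why: Copper-catalysed conjugate borylation of the unhindered β-CH followed by C–B oxidation gives the β-hydroxy ketone; the new carbinol centre is a mixture that is destroyed in step 7.

Step 7
Reactants: 12 (3aS,7aS)-6-hydroxy-3a,7a-dimethyloctahydro-4H-inden-4-one
Product: 13 (3aS,7aS)-3a,7a-dimethyltetrahydro-1H-indene-4,6(5H,7H)-dione
Conditions: Dess–Martin periodinane (1.3 equiv), NaHCO3, CH2Cl2, 0 → 23 °C
Reagents that add atoms: none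
Why: Dess–Martin oxidation of a β-hydroxy ketone gives the 1,3-diketone under non-basic conditions that avoid retro-aldol cleavage.

Step 8
Reactants: 13 (3aS,7aS)-3a,7a-dimethyltetrahydro-1H-indene-4,6(5H,7H)-dione; 14 2-methylallyl acetate (0.95 equiv)
Product: 15 (3aS,7aS)-3a,7a-dimethyl-5-(2-methylallyl)tetrahydro-1H-indene-4,6(5H,7H)-dione
Conditions: Pd(PPh3)4 (3 mol %), Et3N (1.2 equiv), THF, 45 °C
Reagents that add atoms: none
Why: Tsuji–Trost allylation of the soft 1,3-dione nucleophile occurs at the only carbon between the two carbonyls, and limiting the acetate suppresses double allylation.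

Step 9
Reactants: 15 (3aS,7aS)-3a,7a-dimethyl-5-(2-methylallyl)tetrahydro-1H-indene-4,6(5H,7H)-dione
Product: 16 (3aS,7aS)-6-bromo-3a,7a-dimethyl-5-(2-methylallyl)-1,2,3,3a,7,7a-hexahydro-4H-inden-4-one
Conditions: Ph3PBr2 (1.2 equiv), Et3N (1.3 equiv), CH2Cl2, 0 → 23 °C
Reagents that add atoms: dibromotriphenylphosphorane BrP(Br)(c1ccccc1)(c1ccccc1)c1ccccc1
Why: In this β-halo enone synthesis (Piers type) the less hindered enol oxygen, remote from the quaternary carbon, is activated as the oxyphosphonium and replaced by bromide by addition–elimination, leaving the carbonyl next to the quaternary carbon.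

Step 10
Reactants: 16 (3aS,7aS)-6-bromo-3a,7a-dimethyl-5-(2-methylallyl)-1,2,3,3a,7,7a-hexahydro-4H-inden-4-one
Product: 17 (3aS,7aS)-6-bromo-3a,7a-dimethyl-5-(2-methylallyl)-2,3,3a,4,7,7a-hexahydro-1H-inden-4-ol (C4 epimers)
Conditions: NaBH4 (1.2 equiv), CeCl3·7H2O (1.2 equiv), MeOH, −20 → 0 °C
Reagents that add atoms: none
Why: Luche 1,2-reduction masks the ketone as an allylic alcohol; its configuration is irrelevant because it is re-oxidised in step 26.

Step 11
Reactants: 17 (3aS,7aS)-6-bromo-3a,7a-dimethyl-5-(2-methylallyl)-2,3,3a,4,7,7a-hexahydro-1H-inden-4-ol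
Product: 18 (3aS,7aS)-6-bromo-5-(2-hydroxy-2-methylpropyl)-3a,7a-dimethyl-2,3,3a,4,7,7a-hexahydro-1H-inden-4-ol
Conditions: Co(acac)2 (20 mol %), PhSiH3 (3 equiv), O2 (1 atm), THF, 23 °C; then aq Na2S2O3
Reagents that add atoms: dioxygen O=O
Why: Mukaiyama hydration (hydrogen-atom transfer from a cobalt hydride) adds water in the Markovnikov sense to the 1,1-disubstituted alkene only, the tetrasubstituted bromoalkene being inert.

Step 12
Reactants: 18 (3aS,7aS)-6-bromo-5-(2-hydroxy-2-methylpropyl)-3a,7a-dimethyl-2,3,3a,4,7,7a-hexahydro-1H-inden-4-ol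
Product: 19 bis(triethylsilyl) ether of 18
Conditions: TESOTf (2.6 equiv), 2,6-lutidine (4 equiv), CH2Cl2, −78 → 0 °C
Reagents that add atoms: triethylsilyl trifluoromethanesulfonate CC[Si](CC)(CC)OS(=O)(=O)C(F)(F)F
Why: Silyl triflate silylation protects both the hindered secondary and the tertiary alcohol in one operation, as needed for the organolithium step.

Step 13
Reactants: 20 4-methoxy-2-methylphenol
Product: 22 1-(2-hydroxy-5-methoxy-3-methylphenyl)ethan-1-one, via aryl acetate 21 (not isolated)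
Conditions: Ac2O (2.2 equiv), BF3·OEt2 (3 equiv), 90 °C; then aq NaOAc
Reagents that add atoms: acetic anhydride CC(=O)OC(C)=O
Why: O-acetylation followed by BF3-mediated Fries rearrangement delivers the acetyl group to the only free ortho position, the para position being blocked by OMe.

Step 14
Reactants: 22 1-(2-hydroxy-5-methoxy-3-methylphenyl)ethan-1-one; 23 2,2-dimethyl-1,3-dioxan-5-one (1.5 equiv)
Product: 24 6-methoxy-2',2',8-trimethylspiro[chromane-2,5'-[1,3]dioxan]-4-one
Conditions: pyrrolidine (1 equiv), MeOH, 25 → 65 °C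
Reagents that add atoms: none
Why: Kabbe condensation (amine-mediated crossed aldol condensation, then intramolecular oxa-Michael addition of the phenol) closes the chromanone; the ketone partner is symmetric, so no stereocentre arises.

Step 15
Reactants: 24 6-methoxy-2',2',8-trimethylspiro[chromane-2,5'-[1,3]dioxan]-4-one
Product: 25 (6-methoxy-8-methylchromane-2,2-diyl)dimethanol
Conditions: Zn(Hg), conc. HCl, toluene/H2O, reflux
Reagents that add atoms: none
Why: Clemmensen reduction takes the aryl ketone to CH2 and the aqueous acid hydrolyses the acetonide in the same pot, giving the prochiral diol.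

Step 16
Reactants: 25 (6-methoxy-8-methylchromane-2,2-diyl)dimethanol
Product: 26 [(2S)-2-(hydroxymethyl)-6-methoxy-8-methylchroman-2-yl]methyl acetate
Conditions: lipase (Candida antarctica lipase B, immobilised), vinyl acetate (4 equiv), t-BuOMe, 30 °C, stopped at full diol conversion
Reagents that add atoms: vinyl acetate CC(=O)OC=C
Why: Lipase-catalysed enantiotopic-group-selective transesterification (desymmetrisation) of the prochiral diol sets the chroman quaternary stereocentre, and slight over-acylation of the minor enantiomer to diacetate raises the ee.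

Step 17
Reactants: 26 [(2S)-2-(hydroxymethyl)-6-methoxy-8-methylchroman-2-yl]methyl acetate
Product: 27 [(2S)-2-[(benzyloxy)methyl]-6-methoxy-8-methylchroman-2-yl]methyl acetate
Conditions: benzyl 2,2,2-trichloroacetimidate (1.5 equiv), TfOH (5 mol %), CH2Cl2/cyclohexane, 0 → 23 °C
Reagents that add atoms: benzyl 2,2,2-trichloroacetimidate ClC(Cl)(Cl)C(=N)OCc1ccccc1
Why: Acid-catalysed imidate benzylation avoids alkoxide formation, so the acetate cannot migrate between the two arms and the stereocentre is preserved.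

Step 18
Reactants: 27 [(2S)-2-[(benzyloxy)methyl]-6-methoxy-8-methylchroman-2-yl]methyl acetate
Product: 28 [(2R)-2-[(benzyloxy)methyl]-6-methoxy-8-methylchroman-2-yl]methanol
Conditions: K2CO3 (0.5 equiv), MeOH, 23 °C
Reagents that add atoms: none
Why: Transesterification with methanol removes the acetate, and the benzyl ether on the other arm cannot migrate (the descriptor changes only through CIP priorities).

Step 19
Reactants: 28 [(2R)-2-[(benzyloxy)methyl]-6-methoxy-8-methylchroman-2-yl]methanol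
Product: 30 (2S)-2-[(benzyloxy)methyl]-6-methoxy-2,8-dimethylchromane, via triflate 29 (not isolated)
Conditions: Tf2O (1.3 equiv), pyridine (3 equiv), CH2Cl2, −78 → −10 °C; then LiEt3BH (3 equiv), THF, 0 → 23 °C; H2O quench
Reagents that add atoms: none
Why: SN2 hydride displacement of the neopentyl-type triflate by LiEt3BH turns the arm into the C2 methyl group without touching the stereocentre, and the ether arm cannot participate.

Step 20
Reactants: 30 (2S)-2-[(benzyloxy)methyl]-6-methoxy-2,8-dimethylchromane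
Product: 31 [(2S)-6-methoxy-2,8-dimethylchroman-2-yl]methanol
Conditions: H2 (1 atm), Pd/C (10 %), EtOAc/EtOH, 23 °C
Reagents that add atoms: none
Why: Hydrogenolysis cleaves only the benzyl ether, because the chroman C–O bond is not benzylic.

Step 21
Reactants: 31 [(2S)-6-methoxy-2,8-dimethylchroman-2-yl]methanol
Product: 32 (2S)-6-methoxy-2,8-dimethylchromane-2-carbaldehyde
Conditions: Dess–Martin periodinane (1.3 equiv), NaHCO3, CH2Cl2, 0 → 23 °C
Reagents that add atoms: none
Why: Dess–Martin oxidation gives the aldehyde, which has no α-hydrogen and so cannot epimerise.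

Step 22
Reactants: 19 bis(triethylsilyl) ether vinyl bromide; 32 (2S)-6-methoxy-2,8-dimethylchromane-2-carbaldehyde (1.05 equiv)
Product: 34 fragment-coupled allylic carbinol (carbinol epimers), via vinyllithium 33 (not isolated)
Conditions: t-BuLi (2.1 equiv), Et2O/THF, −78 °C; then 32, −78 → −40 °C; H2O quench
Reagents that add atoms: none
Why: Bromine–lithium exchange and 1,2-addition of the vinyllithium to the non-enolisable aldehyde join the fragments; the new carbinol centre forms as a mixture and is removed in step 24.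

Step 23
Reactants: 34 fragment-coupled allylic carbinol
Product: 35 O-alkyl 1H-imidazole-1-carbothioate of 34
Conditions: 1,1'-thiocarbonyldiimidazole (3 equiv), DMAP (0.5 equiv), toluene, 85 °C
Reagents that add atoms: 1,1'-thiocarbonyldiimidazole S=C(n1ccnc1)n1ccnc1
Why: Thiocarbonylation of the hindered secondary alcohol provides the Barton–McCombie radical precursor, and the tertiary oxygen is protected.

Step 24
Reactants: 35 O-alkyl 1H-imidazole-1-carbothioate
Product: 36 (2S)-6-methoxy-2,8-dimethyl-2-({(3aS,7aS)-3a,7a-dimethyl-5-[2-methyl-2-(triethylsilyloxy)propyl]-4-(triethylsilyloxy)-2,3,3a,4,7,7a-hexahydro-1H-inden-6-yl}methyl)chromane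
Conditions: Bu3SnH (3 equiv, 0.5 M), AIBN (0.2 equiv), toluene, 100 °C
Reagents that add atoms: none
Why: In this Barton–McCombie deoxygenation the stabilised allylic radical takes hydrogen at its less substituted terminus, restoring the tetrasubstituted ring alkene and leaving a CH2 link.

Step 25
Reactants: 36 bis(triethylsilyl) ether
Product: 37 (3aS,7aS)-5-(2-hydroxy-2-methylpropyl)-6-{[(2S)-6-methoxy-2,8-dimethylchroman-2-yl]methyl}-3a,7a-dimethyl-2,3,3a,4,7,7a-hexahydro-1H-inden-4-ol (C4 epimers)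
Conditions: TBAF (4 equiv), THF, 50 °C
Reagents that add atoms: none
Why: Fluoride desilylation frees both alcohols while no carbonyl is present, so no base-sensitive enone is exposed.

Step 26
Reactants: 37 diol
Product: 38 CNP0224132.2, (3aS,7aS)-5-(2-hydroxy-2-methylpropyl)-6-{[(2S)-6-methoxy-2,8-dimethylchroman-2-yl]methyl}-3a,7a-dimethyl-1,2,3,3a,7,7a-hexahydro-4H-inden-4-one
Conditions: Dess–Martin periodinane (1.5 equiv), NaHCO3, CH2Cl2, 0 → 23 °C
Reagents that add atoms: none
Why: Dess–Martin oxidation of the secondary allylic alcohol gives the conjugated enone directly; the tertiary alcohol is inert and no stereocentre is touched.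

**Compound list**
1 | 3-chlorocyclohex-2-en-1-one | ClC1=CC(=O)CCC1 | starting material
2 | 1-bromo-3-chloropropane | ClCCCBr | starting material
3 | (3-chloropropyl)magnesium bromide | ClCCC[Mg]Br | intermediate
4 | 3-(3-chloropropyl)cyclohex-2-en-1-one | ClCCCC1=CC(=O)CCC1 | intermediate
5 | dimethylaluminium (R)-3-(3-chloropropyl)-3-methylcyclohex-1-en-1-olate | ClCCC[C@@]1(C)CCCC(O[Al](C)C)=C1 | intermediate
6 | (R)-3-(3-chloropropyl)-3-methylcyclohex-1-en-1-yl acetate | ClCCC[C@@]1(C)CCCC(OC(C)=O)=C1 | intermediate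
7 | lithium (R)-3-(3-chloropropyl)-3-methylcyclohex-1-en-1-olate | ClCCC[C@@]1(C)CCCC(O[Li])=C1 | intermediate
8 | (3R)-3-(3-chloropropyl)-2,3-dimethylcyclohexan-1-one (C2 epimers) | ClCCC[C@@]1(C)CCCC(=O)C1C | intermediate
9 | (3aS,7aS)-3a,7a-dimethyloctahydro-4H-inden-4-one (cis-fused) | C1CC(=O)[C@@]2(C)CCC[C@@]2(C)C1 | intermediate
10 | (3aS,7aS)-3a,7a-dimethyl-1,2,3,3a,7,7a-hexahydro-4H-inden-4-one | C1=CC(=O)[C@@]2(C)CCC[C@@]2(C)C1 | intermediate
11 | (3aS,7aS)-3a,7a-dimethyl-6-(4,4,5,5-tetramethyl-1,3,2-dioxaborolan-2-yl)octahydro-4H-inden-4-one (C6 epimers) | CC1(C)OB(OC1(C)C)C1CC(=O)[C@@]2(C)CCC[C@@]2(C)C1 | intermediate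
12 | (3aS,7aS)-6-hydroxy-3a,7a-dimethyloctahydro-4H-inden-4-one (C6 epimers) | OC1CC(=O)[C@@]2(C)CCC[C@@]2(C)C1 | intermediate
13 | (3aS,7aS)-3a,7a-dimethyltetrahydro-1H-indene-4,6(5H,7H)-dione (cis-3a,7a-dimethylhydrindane-4,6-dione) | O=C1CC(=O)[C@@]2(C)CCC[C@@]2(C)C1 | intermediate
14 | 2-methylallyl acetate | CC(=C)COC(C)=O | starting material
15 | (3aS,7aS)-3a,7a-dimethyl-5-(2-methylallyl)tetrahydro-1H-indene-4,6(5H,7H)-dione (C5 epimers/enol) | O=C1C(CC(C)=C)C(=O)[C@@]2(C)CCC[C@@]2(C)C1 | intermediate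
16 | (3aS,7aS)-6-bromo-3a,7a-dimethyl-5-(2-methylallyl)-1,2,3,3a,7,7a-hexahydro-4H-inden-4-one | BrC1=C(CC(C)=C)C(=O)[C@@]2(C)CCC[C@@]2(C)C1 | intermediate
17 | (3aS,7aS)-6-bromo-3a,7a-dimethyl-5-(2-methylallyl)-2,3,3a,4,7,7a-hexahydro-1H-inden-4-ol (C4 epimers) | BrC1=C(CC(C)=C)C(O)[C@@]2(C)CCC[C@@]2(C)C1 | intermediate
18 | (3aS,7aS)-6-bromo-5-(2-hydroxy-2-methylpropyl)-3a,7a-dimethyl-2,3,3a,4,7,7a-hexahydro-1H-inden-4-ol (C4 epimers) | BrC1=C(CC(C)(C)O)C(O)[C@@]2(C)CCC[C@@]2(C)C1 | intermediate
19 | (3aS,7aS)-6-bromo-3a,7a-dimethyl-5-[2-methyl-2-(triethylsilyloxy)propyl]-4-(triethylsilyloxy)-2,3,3a,4,7,7a-hexahydro-1H-indene (C4 epimers) | BrC1=C(CC(C)(C)O[Si](CC)(CC)CC)C(O[Si](CC)(CC)CC)[C@@]2(C)CCC[C@@]2(C)C1 | intermediate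
20 | 4-methoxy-2-methylphenol | COc1ccc(O)c(C)c1 | starting material
21 | 4-methoxy-2-methylphenyl acetate | COc1ccc(OC(C)=O)c(C)c1 | intermediate
22 | 1-(2-hydroxy-5-methoxy-3-methylphenyl)ethan-1-one | COc1cc(C)c(O)c(c1)C(C)=O | intermediate
23 | 2,2-dimethyl-1,3-dioxan-5-one | CC1(C)OCC(=O)CO1 | starting material
24 | 6-methoxy-2',2',8-trimethylspiro[chromane-2,5'-[1,3]dioxan]-4-one | COc1cc(C)c2c(c1)C(=O)CC1(COC(C)(C)OC1)O2 | intermediate
25 | (6-methoxy-8-methylchromane-2,2-diyl)dimethanol | COc1cc(C)c2c(c1)CCC(CO)(CO)O2 | intermediate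
26 | [(2S)-2-(hydroxymethyl)-6-methoxy-8-methylchroman-2-yl]methyl acetate | COc1cc(C)c2c(c1)CC[C@@](COC(C)=O)(CO)O2 | intermediate
27 | [(2S)-2-[(benzyloxy)methyl]-6-methoxy-8-methylchroman-2-yl]methyl acetate | COc1cc(C)c2c(c1)CC[C@@](COC(C)=O)(COCc1ccccc1)O2 | intermediate
28 | [(2R)-2-[(benzyloxy)methyl]-6-methoxy-8-methylchroman-2-yl]methanol | COc1cc(C)c2c(c1)CC[C@@](CO)(COCc1ccccc1)O2 | intermediate
29 | [(2S)-2-[(benzyloxy)methyl]-6-methoxy-8-methylchroman-2-yl]methyl trifluoromethanesulfonate | COc1cc(C)c2c(c1)CC[C@@](COS(=O)(=O)C(F)(F)F)(COCc1ccccc1)O2 | intermediate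
30 | (2S)-2-[(benzyloxy)methyl]-6-methoxy-2,8-dimethylchromane | COc1cc(C)c2c(c1)CC[C@@](C)(COCc1ccccc1)O2 | intermediate
31 | [(2S)-6-methoxy-2,8-dimethylchroman-2-yl]methanol | COc1cc(C)c2c(c1)CC[C@@](C)(CO)O2 | intermediate
32 | (2S)-6-methoxy-2,8-dimethylchromane-2-carbaldehyde | COc1cc(C)c2c(c1)CC[C@@](C)(C=O)O2 | intermediate
33 | {(3aS,7aS)-3a,7a-dimethyl-5-[2-methyl-2-(triethylsilyloxy)propyl]-4-(triethylsilyloxy)-2,3,3a,4,7,7a-hexahydro-1H-inden-6-yl}lithium | [Li]C1=C(CC(C)(C)O[Si](CC)(CC)CC)C(O[Si](CC)(CC)CC)[C@@]2(C)CCC[C@@]2(C)C1 | intermediate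
34 | [(2S)-6-methoxy-2,8-dimethylchroman-2-yl]{(3aS,7aS)-3a,7a-dimethyl-5-[2-methyl-2-(triethylsilyloxy)propyl]-4-(triethylsilyloxy)-2,3,3a,4,7,7a-hexahydro-1H-inden-6-yl}methanol (carbinol and C4 epimers) | COc1cc(C)c2c(c1)CC[C@@](C)(C(O)C1=C(CC(C)(C)O[Si](CC)(CC)CC)C(O[Si](CC)(CC)CC)[C@@]3(C)CCC[C@@]3(C)C1)O2 | intermediate
35 | O-{[(2S)-6-methoxy-2,8-dimethylchroman-2-yl][hydrindenyl of 34]methyl} 1H-imidazole-1-carbothioate | COc1cc(C)c2c(c1)CC[C@@](C)(C(OC(=S)n1ccnc1)C1=C(CC(C)(C)O[Si](CC)(CC)CC)C(O[Si](CC)(CC)CC)[C@@]3(C)CCC[C@@]3(C)C1)O2 | intermediate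
36 | (2S)-6-methoxy-2,8-dimethyl-2-({(3aS,7aS)-3a,7a-dimethyl-5-[2-methyl-2-(triethylsilyloxy)propyl]-4-(triethylsilyloxy)-2,3,3a,4,7,7a-hexahydro-1H-inden-6-yl}methyl)chromane | COc1cc(C)c2c(c1)CC[C@@](C)(CC1=C(CC(C)(C)O[Si](CC)(CC)CC)C(O[Si](CC)(CC)CC)[C@@]3(C)CCC[C@@]3(C)C1)O2 | intermediate
37 | (3aS,7aS)-5-(2-hydroxy-2-methylpropyl)-6-{[(2S)-6-methoxy-2,8-dimethylchroman-2-yl]methyl}-3a,7a-dimethyl-2,3,3a,4,7,7a-hexahydro-1H-inden-4-ol (C4 epimers) | COc1cc(C)c2c(c1)CC[C@@](C)(CC1=C(CC(C)(C)O)C(O)[C@@]3(C)CCC[C@@]3(C)C1)O2 | intermediate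
38 | CNP0224132.2, (3aS,7aS)-5-(2-hydroxy-2-methylpropyl)-6-{[(2S)-6-methoxy-2,8-dimethylchroman-2-yl]methyl}-3a,7a-dimethyl-1,2,3,3a,7,7a-hexahydro-4H-inden-4-one | COc1cc(C)c2c(c1)CC[C@@](C)(CC1=C(CC(C)(C)O)C(=O)[C@@]3(C)CCC[C@@]3(C)C1)O2 | target

**Step count and risks**

Total steps: 26. Longest linear sequence: 17 steps (steps 1–12, then 22–26); the chroman branch is 9 steps (13–21) before the union.

Most likely to fail, first: step 4, the enolate alkylation that joins two fully substituted carbons. If the tetrasubstituted enolate does not close the ring cleanly, the two C–C bonds are formed in the reverse order. The fallback sets out from enol acetate 6: MeLi gives enolate 7, which, without MeI and on warming with NaI/DMPU, cyclises (5-exo alkylation of the less hindered trisubstituted enolate) to (3aS,7aS)-7a-methyloctahydro-4H-inden-4-one F1. Formylation (HCO2Et, NaH) at the only α-CH2 gives (3aS,7aS)-5-(hydroxymethylene)-7a-methyloctahydro-4H-inden-4-one F2, and n-BuSH/TsOH converts it into (3aS,7aS)-5-[(butylsulfanyl)methylene]-7a-methyloctahydro-4H-inden-4-one F3. With the methylene side blocked, KOt-Bu/MeI methylates the ring-fusion carbon (cis-fused product favoured) to (3aS,7aS)-5-[(butylsulfanyl)methylene]-3a,7a-dimethyloctahydro-4H-inden-4-one F4. Aqueous KOH in diethylene glycol at reflux removes the blocking group, and the fallback comes back to the route at 9.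

Second: step 16, the lipase desymmetrisation, because arm preference and ee on this exact diol are not guaranteed. The fallback uses the same enzyme class in the hydrolytic direction, which leaves the acetate on the opposite arm and so needs a different arm-differentiation sequence. It sets out from diol 25, which is peracetylated (Ac2O, pyridine, DMAP) to (6-methoxy-8-methylchromane-2,2-diyl)bis(methylene) diacetate F5. Lipase-catalysed hydrolysis (phosphate buffer pH 7, t-BuOMe, 30 °C) removes the pro-S acetate and gives [(2R)-2-(hydroxymethyl)-6-methoxy-8-methylchroman-2-yl]methyl acetate F6. Dess–Martin oxidation gives [(2S)-2-formyl-6-methoxy-8-methylchroman-2-yl]methyl acetate F7. Wolff–Kishner reduction (N2H4·H2O, KOH, diethylene glycol, 130 → 195 °C) turns CHO into CH3 and cleaves the acetate in the same pot, and the fallback comes back to the route at alcohol 31.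

Third: step 24 (with its precursor step 23), the radical deoxygenation of a very hindered allylic carbinol next to the tertiary aryl ether. Hydrogen transfer to the wrong allyl terminus or opening of the chroman are possible. The fallback never places oxygen on the linking carbon and sets out from alcohol 31 and bromide 19. Alcohol 31 is converted (Tf2O, 2,6-lutidine, CH2Cl2, −78 °C) into [(2S)-6-methoxy-2,8-dimethylchroman-2-yl]methyl trifluoromethanesulfonate F8. Bromide 19 is lithiated as in step 22 to 33 and transmetallated with MgBr2·OEt2 to {(3aS,7aS)-3a,7a-dimethyl-5-[2-methyl-2-(triethylsilyloxy)propyl]-4-(triethylsilyloxy)-2,3,3a,4,7,7a-hexahydro-1H-inden-6-yl}magnesium bromide F9. Copper-catalysed SN2 coupling of F9 with F8 (CuBr·SMe2 10 mol %, THF, −30 → 0 °C) forms the C(sp2)–CH2 bond directly and comes back to the route at 36, making steps 21–24 unnecessary.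

**Further compounds**
F1 | step 4 | (3aS,7aS)-7a-methyloctahydro-4H-inden-4-one | C1CC(=O)[C@H]2CCC[C@@]2(C)C1
F2 | step 4 | (3aS,7aS)-5-(hydroxymethylene)-7a-methyloctahydro-4H-inden-4-one | C1C(=CO)C(=O)[C@H]2CCC[C@@]2(C)C1
F3 | step 4 | (3aS,7aS)-5-[(butylsulfanyl)methylene]-7a-methyloctahydro-4H-inden-4-one | C1C(=CSCCCC)C(=O)[C@H]2CCC[C@@]2(C)C1
F4 | step 4 | (3aS,7aS)-5-[(butylsulfanyl)methylene]-3a,7a-dimethyloctahydro-4H-inden-4-one | C1C(=CSCCCC)C(=O)[C@@]2(C)CCC[C@@]2(C)C1
F5 | step 16 | (6-methoxy-8-methylchromane-2,2-diyl)bis(methylene) diacetate | COc1cc(C)c2c(c1)CCC(COC(C)=O)(COC(C)=O)O2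
F6 | step 16 | [(2R)-2-(hydroxymethyl)-6-methoxy-8-methylchroman-2-yl]methyl acetate | COc1cc(C)c2c(c1)CC[C@@](CO)(COC(C)=O)O2
F7 | step 16 | [(2S)-2-formyl-6-methoxy-8-methylchroman-2-yl]methyl acetate | COc1cc(C)c2c(c1)CC[C@@](C=O)(COC(C)=O)O2
F8 | step 24 | [(2S)-6-methoxy-2,8-dimethylchroman-2-yl]methyl trifluoromethanesulfonate | COc1cc(C)c2c(c1)CC[C@@](C)(COS(=O)(=O)C(F)(F)F)O2
F9 | step 24 | {(3aS,7aS)-3a,7a-dimethyl-5-[2-methyl-2-(triethylsilyloxy)propyl]-4-(triethylsilyloxy)-2,3,3a,4,7,7a-hexahydro-1H-inden-6-yl}magnesium bromide | Br[Mg]C1=C(CC(C)(C)O[Si](CC)(CC)CC)C(O[Si](CC)(CC)CC)[C@@]2(C)CCC[C@@]2(C)C1
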